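**Retrosynthetic overview**
1. C12–C13: B-alkyl Suzuki–Miyaura coupling of the bicyclic iodide 16 (C1–C12) with the (E)-vinyl iodide 23 (C13–C22/C30, from geranylacetone); C3 ketone and C30 acid are unveiled last.
2. Ring-B stereotriad on a cis-decalin: C8 by equatorial MeCeCl2 addition to an α-alkylidene ketone, C9 by 8-OH-directed (Crabtree) hydrogenation.
3. cis Ring fusion: angular C10 methyl by cuprate addition to a Δ1(9)-octalone (methyl enters syn to H-5).
4. Octalone from 6-methoxy-2-tetralone: ring A is the saturated tetralone ring (present from the start, gem-dimethylated), ring B is the anisole ring, dearomatised later by Birch reduction; C5 is fixed thermodynamically from C3.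
5. First stereocentre (C3 carbinol) by ketoreductase reduction of the achiral dimethyltetralone; C3 ends as the ketone.

Assumption: the SMILES is taken literally; its tags put H-5 on the same face as the C-10 methyl (cis-fused decalin), so the route is built for that cis-fused stereoisomer.

Locants follow polypodane numbering (decalin C1–C10; chain C11–C22; C30 = terminal oxidised carbon). β = face of the C10 methyl. "cis-core" = 3α-OTBS, 4,4-dimethyl, 5β-H, 10β-methyl decalin.

**Route**

Step 1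
Reactants: 1 6-methoxy-2-tetralone
Product: 2 6-methoxy-1,1-dimethyl-2-tetralone
Conditions: NaH (2.3 equiv), MeI (2.5 equiv), THF, 0 °C → rt
Reagents that add atoms: iodomethane, CI
Why: Double enolate C-alkylation at C1, the benzylic α-carbon and most acidic site of a 2-tetralone, so both methyls enter there and no stereocentre is formed.

Step 2
Reactants: 2 6-methoxy-1,1-dimethyl-2-tetralone
Product: 3 (R)-6-methoxy-1,1-dimethyl-1,2,3,4-tetrahydronaphthalen-2-ol
Conditions: (R)-selective ketoreductase (KRED, NADP-dependent alcohol dehydrogenase), NADP+ (cat.), i-PrOH, phosphate buffer pH 7, 10% DMSO, 30 °C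
Reagents that add atoms: none
Why: Ketoreductase-catalysed asymmetric carbonyl reduction, in which the enzyme distinguishes the quaternary benzylic flank from the CH2 flank and delivers hydride to one face, setting the first stereocentre (future C3, R).

Step 3
Reactants: 3 (R)-6-methoxy-1,1-dimethyl-1,2,3,4-tetrahydronaphthalen-2-ol
Product: 4 (R)-6-methoxy-1,1-dimethyl-1,2,3,4,5,8-hexahydronaphthalen-2-ol
Conditions: Li, NH3(l), THF, t-BuOH, −78 → −33 °C; MeOH, H2O
Reagents that add atoms: none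
Why: Birch reduction of the anisole gives the 2,5-dihydro product with the enol ether at C8 and the tetrasubstituted C5=C10 alkene retained, the alkoxide being inert.

Step 4
Reactants: 4 (R)-6-methoxy-1,1-dimethyl-1,2,3,4,5,8-hexahydronaphthalen-2-ol
Product: 6 (4aS,6R)-6-hydroxy-5,5-dimethyl-4,4a,5,6,7,8-hexahydronaphthalen-2(3H)-one, via β,γ-enone 5 (not isolated)
Conditions: 2 M aq HCl, THF/MeOH, 25 → 45 °C to constant epimer ratio; chromatography; minor 4a-epimer re-subjected
Reagents that add atoms: water, O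
Why: Enol-ether hydrolysis and acid-catalysed β,γ→α,β isomerisation form C5 reversibly through the dienol, so the ratio is thermodynamic and favours 6 (equatorial OH, H-3/H-5 cis; estimated about 3:1), with the separable epimer recycled.

Step 5
Reactants: 6 (4aS,6R)-6-hydroxy-5,5-dimethyl-4,4a,5,6,7,8-hexahydronaphthalen-2(3H)-one
Product: 7 (4aS,6R)-6-(tert-butyldimethylsilyloxy)-5,5-dimethyl-4,4a,5,6,7,8-hexahydronaphthalen-2(3H)-one
Conditions: TBSOTf, 2,6-lutidine, CH2Cl2, −78 → 0 °C
Reagents that add atoms: tert-butyldimethylsilyl triflate, CC(C)(C)[Si](C)(C)OS(=O)(=O)C(F)(F)F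
Why: Silylation of the hindered secondary alcohol protects the future C3 ketone through the organometallic steps and touches no stereocentre.

Step 6
Reactants: 7 (4aS,6R)-6-(tert-butyldimethylsilyloxy)-5,5-dimethyl-4,4a,5,6,7,8-hexahydronaphthalen-2(3H)-one
Product: 8 (2R,4aS,8aS)-2-(tert-butyldimethylsilyloxy)-1,1,4a-trimethyl-6-(trimethylsilyloxy)-1,2,3,4,4a,7,8,8a-octahydronaphthalene
Conditions: Me2CuLi (from MeLi, CuI), TMSCl, THF/Et2O, −78 → −30 °C; Et3N, cold NaHCO3
Reagents that add atoms: methyllithium (used as Me2CuLi), [Li]C; chlorotrimethylsilane, C[Si](C)(C)Cl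
Why: Cuprate conjugate addition to a Δ1(9)-2-octalone delivers the angular methyl syn to H-5 (cis fusion; the α-face is also blocked by the axial 4α-methyl), and the enolate is trapped regiospecifically as the Δ8 silyl enol ether.

Step 7
Reactants: 8 Δ8 silyl enol ether; 9 benzyloxyacetaldehyde
Product: 10 9-[2-(benzyloxy)-1-hydroxyethyl]-8-ketone on the cis-core (mixture at C9/C11)
Conditions: TiCl4, CH2Cl2, −78 °C
Reagents that add atoms: none
Why: Mukaiyama aldol of the regiodefined enol silane at C9 with the chelation-activated aldehyde; the two new centres are erased in the next step.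

Step 8
Reactants: 10 aldol adduct
Product: 12 9-[2-(benzyloxy)ethylidene]-8-ketone on the cis-core (E/Z mixture), via mesylate 11 (not isolated)
Conditions: MsCl, Et3N, CH2Cl2, 0 °C; then DBU, rt
Reagents that add atoms: none
Why: Mesylation and E1cB elimination give the α-alkylidene ketone; alkene geometry is irrelevant because C11 becomes CH2.

Step 9
Reactants: 12 α-alkylidene ketone
Product: 13 9-[2-(benzyloxy)ethylidene]-8β-methyl-8α-hydroxy cis-core
Conditions: MeLi, CeCl3, THF, −78 °C
Reagents that add atoms: methyllithium (used as MeCeCl2), [Li]C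
Why: Organocerium 1,2-addition to the enone carbonyl; with the quaternary C4 equatorial on ring B the C1 methylene is axial on the α-face and blocks axial attack, so methyl enters equatorially from β, giving 8β-Me/8α-OH.

Step 10
Reactants: 13 tertiary allylic alcohol
Product: 14 9β-[2-(benzyloxy)ethyl]-8β-methyl-8α-hydroxy cis-core (9α-H)
Conditions: [Ir(cod)(PCy3)(py)]PF6 (10 mol %), H2 (1 atm), CH2Cl2, rt
Reagents that add atoms: none
Why: Hydroxyl-directed (Crabtree) hydrogenation, in which iridium bound to the axial 8α-OH delivers H2 to the α-face of the exocyclic alkene, so H-9 is α and the side chain β.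

Step 11
Reactants: 14 benzyl ether
Product: 15 9β-(2-hydroxyethyl)-8β-methyl-8α-hydroxy cis-core
Conditions: H2 (1 atm), Pd(OH)2/C, EtOAc/EtOH, rt
Reagents that add atoms: none
Why: Hydrogenolysis of the benzyl ether with no stereocentre involved and the silyl ether untouched.

Step 12
Reactants: 15 diol
Product: 16 9β-(2-iodoethyl)-8β-methyl-8α-hydroxy cis-core
Conditions: I2, PPh3, imidazole, CH2Cl2, 0 °C
Reagents that add atoms: iodine, II
Why: Appel-type iodination converts only the primary alcohol, and the trans-diaxial C11/O8 arrangement disfavours cyclic-ether formation.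

Step 13
Reactants: 17 (E)-geranylacetone
Product: 19 (E)-6,10-dimethylundeca-5,9-dien-1-yne, via enol phosphate 18 (not isolated)
Conditions: LDA, THF, −78 °C; ClP(O)(OEt)2; then LDA (2.3 equiv), −78 °C → rt
Reagents that add atoms: none
Why: Negishi methyl ketone → terminal alkyne conversion via the kinetic terminal enolate, its enol phosphate and base-induced elimination; the 5E alkene is untouched.

Step 14
Reactants: 19 (E)-6,10-dimethylundeca-5,9-dien-1-yne
Product: 20 (2E,6E)-2,6-dimethylundeca-2,6-dien-10-yn-1-ol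
Conditions: SeO2 (cat.), t-BuOOH, salicylic acid (cat.), CH2Cl2, rt; NaBH4, MeOH, 0 °C
Reagents that add atoms: tert-butyl hydroperoxide, CC(C)(C)OO
Why: Sharpless SeO2/t-BuOOH allylic oxidation (ene then [2,3]-shift) is selective for the (E)-methyl of the terminal trisubstituted alkene and gives the (E)-allylic alcohol.

Step 15
Reactants: 20 (2E,6E)-2,6-dimethylundeca-2,6-dien-10-yn-1-ol
Product: 21 tert-butyl{[(2E,6E)-2,6-dimethylundeca-2,6-dien-10-yn-1-yl]oxy}dimethylsilane
Conditions: TBSCl, imidazole, DMF, rt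
Reagents that add atoms: tert-butyldimethylsilyl chloride, CC(C)(C)[Si](C)(C)Cl
Why: Standard silylation of the primary allylic alcohol so that it survives the organoaluminium and organolithium steps.

Step 16
Reactants: 21 silyl ether alkyne
Product: 23 tert-butyl{[(2E,6E,10E)-11-iodo-2,6,10-trimethylundeca-2,6,10-trien-1-yl]oxy}dimethylsilane, via alkenylalane 22 (not isolated)
Conditions: Me3Al, Cp2ZrCl2 (25 mol %), CH2Cl2, rt; then I2, THF, −30 °C
Reagents that add atoms: trimethylaluminium, C[Al](C)C; iodine, II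
Why: Zr-catalysed Negishi carboalumination adds Me–Al syn across the terminal alkyne (Me to the internal carbon), and iodinolysis with retention gives the (E)-vinyl iodide.

Step 17
Reactants: 16 iodide; 23 vinyl iodide
Product: 26 3α,30-bis(tert-butyldimethylsilyloxy)-5β-polypoda-13E,17E,21E-trien-8α-ol, via dilithio species 24 (not isolated), via borate 25 (not isolated)
Conditions: 16, t-BuLi (3.1 equiv), Et2O, −78 °C; B-MeO-9-BBN, THF, −78 °C → rt; then 23, PdCl2(dppf) (5 mol %), AsPh3, aq K3PO4, DMF, rt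
Reagents that add atoms: none
Why: B-alkyl Suzuki–Miyaura coupling (I/Li exchange, borate formation, Pd-catalysed sp3–sp2 coupling) joins C12 to C13 with retention of the 13E geometry and no effect on the ring stereocentres.

Step 18
Reactants: 26 bis-silyl ether
Product: 27 5β-polypoda-13E,17E,21E-triene-3α,8α,30-triol
Conditions: TBAF, THF, 55 °C
Reagents that add atoms: none
Why: Fluoride desilylation removes both TBS groups (the hindered C3 ether needs heat) under non-acidic conditions that spare the tertiary alcohol.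

Step 19
Reactants: 27 triol
Product: 28 8α-hydroxy-3-oxo-5β-polypoda-13E,17E,21E-trien-30-al
Conditions: Dess–Martin periodinane (2.5 equiv), NaHCO3, CH2Cl2, rt
Reagents that add atoms: none
Why: Dess–Martin oxidation converts the C3 secondary alcohol to the ketone and the allylic primary alcohol to the enal, while the tertiary 8-OH cannot react and C5 (flanked by quaternary C4) cannot epimerise.

Step 20
Reactants: 28 keto enal
Product: 29 Myrrhanone B (target, as given)
Conditions: NaClO2, NaH2PO4, 2-methyl-2-butene, t-BuOH/H2O, 0 °C → rt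
Reagents that add atoms: sodium chlorite, [Na+].[O-]Cl=O
Why: Pinnick oxidation takes the enal to the (E)-2-methyl-2-enoic acid, with the HOCl scavenger protecting the trisubstituted alkenes and no stereocentre touched.

**Compound list**
1 | 6-methoxy-3,4-dihydronaphthalen-2(1H)-one | COc1ccc2c(c1)CCC(=O)C2 | starting material
2 | 6-methoxy-1,1-dimethyl-3,4-dihydronaphthalen-2(1H)-one | COc1ccc2c(c1)CCC(=O)C2(C)C | intermediate
3 | (R)-6-methoxy-1,1-dimethyl-1,2,3,4-tetrahydronaphthalen-2-ol | COc1ccc2c(c1)CC[C@@H](O)C2(C)C | intermediate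
4 | (R)-6-methoxy-1,1-dimethyl-1,2,3,4,5,8-hexahydronaphthalen-2-ol | COC1=CCC2=C(C1)CC[C@@H](O)C2(C)C | intermediate
5 | (R)-6-hydroxy-5,5-dimethyl-3,4,5,6,7,8-hexahydronaphthalen-2(1H)-one (β,γ-enone) | O=C1CCC2=C(C1)CC[C@@H](O)C2(C)C | intermediate
6 | (4aS,6R)-6-hydroxy-5,5-dimethyl-4,4a,5,6,7,8-hexahydronaphthalen-2(3H)-one (3α-OH, 5β-H) | O=C1C=C2CC[C@@H](O)C(C)(C)[C@H]2CC1 | intermediate
7 | (4aS,6R)-6-(tert-butyldimethylsilyloxy)-5,5-dimethyl-4,4a,5,6,7,8-hexahydronaphthalen-2(3H)-one | O=C1C=C2CC[C@@H](O[Si](C)(C)C(C)(C)C)C(C)(C)[C@H]2CC1 | intermediate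
8 | (2R,4aS,8aS)-2-(TBSO)-1,1,4a-trimethyl-6-(trimethylsilyloxy)-1,2,3,4,4a,7,8,8a-octahydronaphthalene (cis-fused Δ8 enol silane) | C[Si](C)(C)OC1=C[C@@]2(C)CC[C@@H](O[Si](C)(C)C(C)(C)C)C(C)(C)[C@H]2CC1 | intermediate
9 | 2-(benzyloxy)acetaldehyde | O=CCOCc1ccccc1 | starting material
10 | 9-[2-(benzyloxy)-1-hydroxyethyl]-8-ketone, cis-core (C9/C11 mixture, not defined) | OC(COCc1ccccc1)C1[C@@]2(C)CC[C@@H](O[Si](C)(C)C(C)(C)C)C(C)(C)[C@H]2CCC1=O | intermediate
11 | mesylate of 10 | CS(=O)(=O)OC(COCc1ccccc1)C1[C@@]2(C)CC[C@@H](O[Si](C)(C)C(C)(C)C)C(C)(C)[C@H]2CCC1=O | intermediate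
12 | 9-[2-(benzyloxy)ethylidene]-8-ketone, cis-core (E/Z not defined) | C(COCc1ccccc1)=C1[C@@]2(C)CC[C@@H](O[Si](C)(C)C(C)(C)C)C(C)(C)[C@H]2CCC1=O | intermediate
13 | 9-[2-(benzyloxy)ethylidene]-8β-methyl-8α-ol, cis-core | C(COCc1ccccc1)=C1[C@@]2(C)CC[C@@H](O[Si](C)(C)C(C)(C)C)C(C)(C)[C@H]2CC[C@@]1(C)O | intermediate
14 | 9β-[2-(benzyloxy)ethyl]-8β-methyl-8α-ol, cis-core (9α-H) | c1ccccc1COCC[C@@H]1[C@@]2(C)CC[C@@H](O[Si](C)(C)C(C)(C)C)C(C)(C)[C@H]2CC[C@@]1(C)O | intermediate
15 | 9β-(2-hydroxyethyl)-8β-methyl-8α-ol, cis-core | OCC[C@@H]1[C@@]2(C)CC[C@@H](O[Si](C)(C)C(C)(C)C)C(C)(C)[C@H]2CC[C@@]1(C)O | intermediate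
16 | 9β-(2-iodoethyl)-8β-methyl-8α-ol, cis-core | ICC[C@@H]1[C@@]2(C)CC[C@@H](O[Si](C)(C)C(C)(C)C)C(C)(C)[C@H]2CC[C@@]1(C)O | intermediate
17 | (E)-6,10-dimethylundeca-5,9-dien-2-one (geranylacetone) | CC(C)=CCC/C(C)=C/CCC(C)=O | starting material
18 | diethyl (E)-6,10-dimethylundeca-1,5,9-trien-2-yl phosphate | CC(C)=CCC/C(C)=C/CCC(=C)OP(=O)(OCC)OCC | intermediate
19 | (E)-6,10-dimethylundeca-5,9-dien-1-yne | CC(C)=CCC/C(C)=C/CCC#C | intermediate
20 | (2E,6E)-2,6-dimethylundeca-2,6-dien-10-yn-1-ol | OC/C(C)=C/CC/C(C)=C/CCC#C | intermediate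
21 | tert-butyl{[(2E,6E)-2,6-dimethylundeca-2,6-dien-10-yn-1-yl]oxy}dimethylsilane | CC(C)(C)[Si](C)(C)OC/C(C)=C/CC/C(C)=C/CCC#C | intermediate
22 | dimethyl[(1E,5E,9E)-11-(TBSO)-2,6,10-trimethylundeca-1,5,9-trien-1-yl]alane | CC(C)(C)[Si](C)(C)OC/C(C)=C/CC/C(C)=C/CC/C(C)=C/[Al](C)C | intermediate
23 | tert-butyl{[(2E,6E,10E)-11-iodo-2,6,10-trimethylundeca-2,6,10-trien-1-yl]oxy}dimethylsilane | CC(C)(C)[Si](C)(C)OC/C(C)=C/CC/C(C)=C/CC/C(C)=C/I | intermediate
24 | dilithio species from 16 (C12–Li, O8–Li) | [Li]CC[C@@H]1[C@@]2(C)CC[C@@H](O[Si](C)(C)C(C)(C)C)C(C)(C)[C@H]2CC[C@@]1(C)O[Li] | intermediate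
25 | lithium B-alkyl-B-methoxy-9-BBN borate from 24 | [Li+].CO[B-]1(CC[C@@H]3[C@@]4(C)CC[C@@H](O[Si](C)(C)C(C)(C)C)C(C)(C)[C@H]4CC[C@@]3(C)O[Li])C2CCCC1CCC2 | intermediate
26 | 3α,30-bis(TBSO)-5β-polypoda-13E,17E,21E-trien-8α-ol | CC(C)(C)[Si](C)(C)OC/C(C)=C/CC/C(C)=C/CC/C(C)=C/CC[C@@H]1[C@@]2(C)CC[C@@H](O[Si](C)(C)C(C)(C)C)C(C)(C)[C@H]2CC[C@@]1(C)O | intermediate
27 | 5β-polypoda-13E,17E,21E-triene-3α,8α,30-triol | OC/C(C)=C/CC/C(C)=C/CC/C(C)=C/CC[C@@H]1[C@@]2(C)CC[C@@H](O)C(C)(C)[C@H]2CC[C@@]1(C)O | intermediate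
28 | 8α-hydroxy-3-oxo-5β-polypoda-13E,17E,21E-trien-30-al | O=C/C(C)=C/CC/C(C)=C/CC/C(C)=C/CC[C@@H]1[C@@]2(C)CCC(=O)C(C)(C)[C@H]2CC[C@@]1(C)O | intermediate
29 | Myrrhanone B | C/C(=C\CC/C(C)=C/CC[C@@H]1[C@@]2(C)CCC(=O)C(C)(C)[C@H]2CC[C@@]1(C)O)CC/C=C(\C)C(=O)O | target

**Count**
Total steps: 20. Longest linear sequence: 16 (steps 1–12, then 17–20); steps 13–16 form the side-chain branch.

**Three steps most likely to fail**

Step 4 has only a modest thermodynamic bias at C5 and depends on separating and recycling epimers. The fallback replaces substrate-controlled equilibration by catalyst-controlled kinetic protonation. It sets out from 4: mild hydrolysis (oxalic acid, aq MeOH, 0 °C) stops at the isolable β,γ-enone 5, which is silylated (TBSOTf, 2,6-lutidine) to (R)-6-(tert-butyldimethylsilyloxy)-5,5-dimethyl-3,4,5,6,7,8-hexahydronaphthalen-2(1H)-one F1. A cinchona-derived primary–tertiary diamine with an acid co-catalyst (dienamine proton shuttle, matched enantiomer) then moves the alkene into conjugation and places H-5 on the β-face. This gives 7 directly, where the fallback rejoins the route.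

Step 6 is a cuprate addition to a hindered enone whose β-carbon is flanked by the C4 quaternary centre; it may be slow or lose facial control. The fallback makes the angular methyl by directed cyclopropanation and reductive ring opening. It sets out from 7: CBS reduction ((R)-Me-CBS, BH3·SMe2) gives the 8β-allylic alcohol (2S,4aS,6R)-6-(tert-butyldimethylsilyloxy)-5,5-dimethyl-2,3,4,4a,5,6,7,8-octahydronaphthalen-2-ol F2. Hydroxyl-directed Simmons–Smith reaction (Et2Zn, CH2I2) gives the 9,10β-methano alcohol F3, and Dess–Martin oxidation gives the cyclopropyl ketone F4. Li/NH3 cleaves the external cyclopropane bond to a C10 β-methyl and the C8 enolate, which is trapped with TMSCl to rejoin the route at 8.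

Step 10 must hydrogenate a very hindered alkene on the concave face; if direction by the 8-OH fails, the 9-epimer forms.

Further compounds
F1 | step 4 | (R)-6-(tert-butyldimethylsilyloxy)-5,5-dimethyl-3,4,5,6,7,8-hexahydronaphthalen-2(1H)-one | O=C1CCC2=C(C1)CC[C@@H](O[Si](C)(C)C(C)(C)C)C2(C)C
F2 | step 6 | (2S,4aS,6R)-6-(tert-butyldimethylsilyloxy)-5,5-dimethyl-2,3,4,4a,5,6,7,8-octahydronaphthalen-2-ol (8β-OH) | O[C@@H]1C=C2CC[C@@H](O[Si](C)(C)C(C)(C)C)C(C)(C)[C@H]2CC1
F3 | step 6 | 9,10β-methano-8β-hydroxy-3α-(TBSO)-4,4-dimethyl-5β-H decalin | O[C@H]1CC[C@@H]2C(C)(C)[C@H](O[Si](C)(C)C(C)(C)C)CC[C@@]23C[C@@H]13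
F4 | step 6 | 9,10β-methano-8-oxo-3α-(TBSO)-4,4-dimethyl-5β-H decalin | O=C1CC[C@@H]2C(C)(C)[C@H](O[Si](C)(C)C(C)(C)C)CC[C@@]23C[C@@H]13
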